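**Plan**
- Cuts: C11=C12 and C11'=C12' (two Wittig reactions on a C10 dialdehyde), C7=C8 (Horner–Wadsworth–Emmons with a C5 phosphonate), C6'–C7' (Sonogashira), and in ring A the bonds C2–C3 and C1–C6 ([4+2]).
- Enabling feature (carotenoid numbering; ring A = C1 CMe2, C3 CHOH, C5 C(Me)OH, C6 C(OH) carrying C7): O3 and C7 lie on one face of ring A, 1,4 to each other. They can therefore be joined as an O3–C7(=O) lactone, which is the bridge a 2-pyrone keeps after cycloaddition.
- Ring A, forward: crotonaldehyde and diethyl oxalate give 3-hydroxy-4-methyl-2-pyrone, and methacrolein then closes ring A. The later operations are CHO to CH3, lactone to lactol to C15 dienoate, O3 silylation, O6-directed epoxidation, hydride at C4, and formation of the C15 phosphonium salt.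
- Ring B and chain, forward: ring B is bought as (4R,6R)-actinol. Enol triflate and Sonogashira coupling give a C15 salt, the C10 dialdehyde extends it to a C25 aldehyde, a last Wittig reaction joins C15 and C25, and desilylation follows.
- Stereochemistry: C3 comes from the chiral amine and C6 from the bridge. C5 comes from oxygen delivery by O6–H and C3' from actinol. The E alkenes come from the phosphonate anion and from tributylphosphonium ylides.

Key step: step 5

Assumption: the pseudoenantiomer of the primary amine, quinine- or quinidine-derived, is chosen so that it gives the bridgehead configuration drawn for the cycloadduct.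

**Step 1**
Reactants: 1 (E)-but-2-enal
Product: 3 2-(2-bromopropyl)-1,3-dioxane (racemic), via 3-bromobutanal 2 (not isolated)
Conditions: HBr (g), CH2Cl2, 0 °C; then HO(CH2)3OH, TsOH·H2O (cat.), rt
Reagents that add atoms: hydrogen bromide, Br; propane-1,3-diol, OCCCO
Why: Conjugate addition of HBr to the enal followed by acid-catalysed acetalisation is the standard entry to beta-bromo acetals; the bromine-bearing carbon is racemic and becomes sp2 in step 3.

**Step 2**
Reactants: 3 2-(2-bromopropyl)-1,3-dioxane; 4 diethyl oxalate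
Product: 6 ethyl 4-(1,3-dioxan-2-yl)-3-methyl-2-oxobutanoate (racemic), via Grignard reagent 5 (not isolated)
Conditions: Mg, THF, 30 °C; then added to 4 (2 equiv), THF, −78 °C; aq. NH4Cl
Reagents that add atoms: none
Why: The dioxane-masked homoenolate Grignard reagent is stable in THF, and its single addition to excess oxalate at low temperature (the tetrahedral adduct lasts until the quench) is the classical alpha-keto ester synthesis.

**Step 3**
Reactants: 6 ethyl 4-(1,3-dioxan-2-yl)-3-methyl-2-oxobutanoate
Product: 8 4-methyl-2-oxo-2H-pyran-3-yl acetate, via keto aldehyde acid 7 (not isolated)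
Conditions: LiOH, THF–H2O, 0 °C; 2 M HCl (pH 1), 40 °C; EtOAc extraction; then Ac2O, NaOAc, 80 °C
Reagents that add atoms: lithium hydroxide, [Li+].[OH-]; water, O; acetic anhydride, CC(=O)OC(C)=O
Why: Enol lactonisation of a 5-oxo acid with buffered acetic anhydride closes the acid on the enolised aldehyde and acetylates the enolised ketone (the conditions that turn aldaric acids into 3-acetoxy-2-pyrones); this medium is preferred to hot mineral acid, which would favour Paal–Knorr closure of the 1,4-dicarbonyl unit to the isomeric furoic acid.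

**Step 4**
Reactants: 8 4-methyl-2-oxo-2H-pyran-3-yl acetate
Product: 9 3-hydroxy-4-methyl-2H-pyran-2-one
Conditions: 1 M HCl, THF, 40 °C
Reagents that add atoms: none
Why: Acid hydrolysis of the phenol-like enol acetate should be faster than opening of the aromatic pyrone ring.

**Step 5**
Reactants: 9 3-hydroxy-4-methyl-2H-pyran-2-one; 10 methacrolein
Product: 11 (1S,4R,8S)-4-hydroxy-5,8-dimethyl-3-oxo-2-oxabicyclo[2.2.2]oct-5-ene-8-carbaldehyde (formyl group syn to the alkene bridge)
Conditions: 9-amino-9-deoxy-epi-quinine or 9-amino-9-deoxy-epi-quinidine (20 mol %; the pseudoenantiomer that delivers the 1S,4R product), CF3CO2H (40 mol %), 10 (3 equiv), CH2Cl2, −20 °C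
Reagents that add atoms: none
Why: Proposed new method: the primary amine of the catalyst condenses with 10 to an iminium ion while the quinuclidine nitrogen deprotonates the 3-hydroxyl of 9, so that the remote dienolate carbon (pyrone C6, future C3) adds to the CH2 terminus (future C2) and the resulting enamine carbon (future C1) closes on the ketone-like pyrone C3 (future C6), stepwise or as one asynchronous [4+2] event. The closest known reaction type is the cinchona-amine-catalysed asymmetric Diels–Alder reaction of 3-hydroxy-2-pyrones with simple enones and with alpha-substituted acrylonitriles; an alpha-branched enal has not been used in it, although primary cinchona amines are the established activators of alpha-branched enals. Ring A closes in a 6-(enolexo)-exo-trig aldol mode (suprafacially in the concerted picture) inside the 2-oxabicyclo[2.2.2]octenone, with the lactone O–C(=O) unit as the third bridge. C3 is set by the face of the ion-paired dienolate that the catalyst-bound iminium ion can reach, C6 follows from C3 because both new bonds must lie on one face of the planar pyrone, and C1 depends only on endo or exo placement of the formyl group and is erased in step 7, so either epimer converges. The step needs regiochemistry, which the substrate secures by matching the donor terminus of its 1-oxido-diene with the acceptor terminus of the enal, and one absolute facial sense, which rests on the catalyst because the flat pyrone has no bias of its own. The low temperature keeps the bridge from leaving as CO2.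

**Step 6**
Reactants: 11 the formyl lactone
Product: 12 N'-[(E)-{(1S,4R,8R)-4-hydroxy-5,8-dimethyl-3-oxo-2-oxabicyclo[2.2.2]oct-5-en-8-yl}methylidene]-4-methylbenzenesulfonohydrazide
Conditions: TsNHNH2, MgSO4, THF, rt
Reagents that add atoms: 4-methylbenzenesulfonohydrazide, Cc1ccc(cc1)S(=O)(=O)NN
Why: In this hydrazone condensation only the aldehyde can react, and the near-neutral medium avoids retro-aldol cleavage of the C1–C6 bond.

**Step 7**
Reactants: 12 the tosylhydrazone
Product: 14 (1S,4S)-4-hydroxy-5,8,8-trimethyl-2-oxabicyclo[2.2.2]oct-5-en-3-one, via tosylhydrazine 13 (not isolated)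
Conditions: catecholborane (3 equiv), CHCl3, −10 to 0 °C; then NaOAc·3H2O, 45 °C
Reagents that add atoms: none
Why: Caglioti-type deoxygenation (hydride addition to C=N, then acetate-induced loss of sulfinate and N2) turns CH=N into CH3 well below the temperature of CO2 extrusion, the lactone and the trisubstituted alkene are inert to catecholborane, and the C8 stereocentre disappears as C1 becomes CMe2.

**Step 8**
Reactants: 14 the gem-dimethyl lactone
Product: 15 (1S,4S)-5,8,8-trimethyl-2-oxabicyclo[2.2.2]oct-5-ene-3,4-diol (lactol epimers)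
Conditions: i-Bu2AlH (2.3 equiv), CH2Cl2, −78 °C; aq. potassium sodium tartrate
Reagents that add atoms: none
Why: In this partial lactone reduction the aluminium-bound tetrahedral adduct persists at −78 °C, one equivalent is consumed by the tertiary hydroxyl, and the new lactol carbon is an inconsequential epimer mixture.

**Step 9**
Reactants: 15 the lactol; 16 triethyl 3-methyl-4-phosphonocrotonate
Product: 19 ethyl (2E,4E)-5-[(1S,4S)-1,4-dihydroxy-2,6,6-trimethylcyclohex-2-en-1-yl]-3-methylpenta-2,4-dienoate, via lithiated phosphonate 17 (not isolated), via hydroxy aldehyde 18 (not isolated)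
Conditions: 16 (4 equiv), LiN(SiMe3)2 (4 equiv), THF–DMPU, −78 °C; then 15, −78 °C to rt; aq. NH4Cl
Reagents that add atoms: none
Why: This is a Horner–Wadsworth–Emmons olefination of a lactol through its open tautomer, whose share is raised by the boat strain of the bicycle; the allylic phosphonate anion should give the E C7=C8 bond and mainly the 9E dienoate, any 9Z isomer being removed by chromatography.

**Step 10**
Reactants: 19 the C15 diol ester
Product: 20 ethyl (2E,4E)-5-[(1S,4S)-4-{[tert-butyl(dimethyl)silyl]oxy}-1-hydroxy-2,6,6-trimethylcyclohex-2-en-1-yl]-3-methylpenta-2,4-dienoate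
Conditions: TBSCl, imidazole, DMF, 0 °C
Reagents that add atoms: tert-butyldimethylsilyl chloride, CC(C)(C)[Si](C)(C)Cl
Why: Silylation picks the secondary O3–H over the crowded tertiary O6–H, and capping O3 shuts off Payne migration of the later 4,5-epoxide.

**Step 11**
Reactants: 20 the silyl ether
Product: 21 ethyl (2E,4E)-5-[(1R,2S,5S,6R)-5-{[tert-butyl(dimethyl)silyl]oxy}-2-hydroxy-1,3,3-trimethyl-7-oxabicyclo[4.1.0]heptan-2-yl]-3-methylpenta-2,4-dienoate
Conditions: VO(acac)2 (5 mol %), t-BuOOH (decane), CH2Cl2, 0 °C to rt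
Reagents that add atoms: tert-butyl hydroperoxide, CC(C)(C)OO
Why: In this vanadium-catalysed hydroxyl-directed epoxidation the tertiary O6–H binds the metal peroxide and delivers oxygen to C4=C5 on its own face, which is also the face away from the O3 silyl ether; this sets C5 (and C4) with O5 cis to O6 and leaves the electron-poor dienoate untouched.

**Step 12**
Reactants: 21 the epoxy ester
Product: 22 (2E,4E)-5-[(1S,2R,4S)-4-{[tert-butyl(dimethyl)silyl]oxy}-1,2-dihydroxy-2,6,6-trimethylcyclohexyl]-3-methylpenta-2,4-dien-1-ol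
Conditions: LiAlH4 (5 equiv), THF, 0 °C to rt; aq. NaOH work-up
Reagents that add atoms: none
Why: LiAlH4 reduces the ester to the allylic alcohol and opens the epoxide by SN2 attack at the secondary C4 opposite to oxygen, the trans-diaxial (Fürst–Plattner) mode that also leads to the more stable chair, so the C5–O bond and its configuration are not touched.

**Step 13**
Reactants: 22 the C15 alcohol
Product: 24 tributyl{(2E,4E)-5-[(1S,2R,4S)-4-{[tert-butyl(dimethyl)silyl]oxy}-1,2-dihydroxy-2,6,6-trimethylcyclohexyl]-3-methylpenta-2,4-dien-1-yl}phosphonium chloride, via allylic chloride 23 (not isolated)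
Conditions: MsCl, LiCl, 2,4,6-collidine, DMF, 0 °C; then PBu3, CH2Cl2, rt
Reagents that add atoms: lithium chloride, [Li+].[Cl-]; tributylphosphine, CCCCP(CCCC)CCCC
Why: Buffered mesylate-to-chloride exchange touches only the primary allylic alcohol, and SN2 quaternisation of PBu3 gives the salt without the acid that would ionise the tertiary allylic C6–OH.

**Step 14**
Reactants: 25 (4R,6R)-4-hydroxy-2,2,6-trimethylcyclohexan-1-one (actinol)
Product: 26 (4R,6R)-4-{[tert-butyl(dimethyl)silyl]oxy}-2,2,6-trimethylcyclohexan-1-one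
Conditions: TBSCl, imidazole, DMF, rt
Reagents that add atoms: tert-butyldimethylsilyl chloride, CC(C)(C)[Si](C)(C)Cl
Why: This is a standard silylation of a secondary alcohol; the carbinol centre (future C3') is bought and not touched.

**Step 15**
Reactants: 26 the silyloxy ketone
Product: 28 (4R)-4-{[tert-butyl(dimethyl)silyl]oxy}-2,6,6-trimethylcyclohex-1-en-1-yl trifluoromethanesulfonate, via lithium enolate 27 (not isolated)
Conditions: LiN(i-Pr)2, THF, −78 to 0 °C; then PhNTf2, −78 °C to rt
Reagents that add atoms: N-phenylbis(trifluoromethanesulfonimide), O=S(=O)(N(c1ccccc1)S(=O)(=O)C(F)(F)F)C(F)(F)F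
Why: The ketone has a single alpha-hydrogen, so deprotonation and O-triflation can give only one tetrasubstituted enol triflate; the methyl-bearing stereocentre is erased and the silyloxy centre is remote.

**Step 16**
Reactants: 28 the enol triflate; 29 (E)-3-methylpent-2-en-4-yn-1-ol
Product: 30 (2E)-5-[(4R)-4-{[tert-butyl(dimethyl)silyl]oxy}-2,6,6-trimethylcyclohex-1-en-1-yl]-3-methylpent-2-en-4-yn-1-ol
Conditions: Pd(PPh3)4 (5 mol %), CuI (10 mol %), i-Pr2NH, DMF, rt to 40 °C
Reagents that add atoms: none
Why: Sonogashira coupling of an enol triflate with a terminal alkyne forms C6'–C7', tolerates the free allylic alcohol and the silyl ether, and keeps the E geometry of 29.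

**Step 17**
Reactants: 30 the acetylenic C15 alcohol
Product: 32 tributyl{(2E)-5-[(4R)-4-{[tert-butyl(dimethyl)silyl]oxy}-2,6,6-trimethylcyclohex-1-en-1-yl]-3-methylpent-2-en-4-yn-1-yl}phosphonium chloride, via allylic chloride 31 (not isolated)
Conditions: MsCl, LiCl, 2,4,6-collidine, DMF, 0 °C; then PBu3, CH2Cl2, rt
Reagents that add atoms: lithium chloride, [Li+].[Cl-]; tributylphosphine, CCCCP(CCCC)CCCC
Why: The same mesylate-to-chloride exchange and SN2 quaternisation as in step 13 proceed under conditions that leave the enyne geometry alone.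

**Step 18**
Reactants: 32 the ring B phosphonium salt; 33 (2E,4E,6E)-2,7-dimethylocta-2,4,6-trienedial
Product: 35 (3R)-3-{[tert-butyl(dimethyl)silyl]oxy}-7,8-didehydro-12'-apo-beta-caroten-12'-al (all-E), via ylide 34 (not isolated)
Conditions: 33 (3 equiv), NaOMe, CH2Cl2, 0 °C to rt, dark
Reagents that add atoms: none
Why: In this Wittig olefination excess dialdehyde limits double condensation, and allylic tributylphosphonium ylides favour the E alkene, so no thermal equilibration is needed that could scramble the C9'=C10' bond next to the alkyne.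

**Step 19**
Reactants: 24 the ring A phosphonium salt; 35 the C25 aldehyde
Product: 37 (3S,5R,6S,3'R)-3,3'-bis{[tert-butyl(dimethyl)silyl]oxy}-7',8'-didehydro-5,6-dihydro-beta,beta-carotene-5,6-diol (all-E), via ylide 36 (not isolated)
Conditions: NaOMe, CH2Cl2, rt, dark, Ar
Reagents that add atoms: none
Why: This Wittig olefination forms C11=C12 with the E preference of tributylphosphonium allyl ylides; the tertiary hydroxyls are tolerated by methoxide, and no stereocentre is involved.

**Step 20**
Reactants: 37 the bis-silyl ether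
Product: 38 (3S,5R,6S,3'R)-7',8'-didehydro-5,6-dihydro-beta,beta-carotene-3,5,6,3'-tetrol
Conditions: Bu4NF, THF, 0 °C to rt, dark
Reagents that add atoms: none
Why: Fluoride-induced desilylation frees both secondary alcohols under conditions that leave the polyene, the alkyne and the acid-sensitive tertiary allylic alcohol unchanged.

**Compound list**
1 | (E)-but-2-enal | C/C=C/C=O | starting material
2 | 3-bromobutanal (racemic) | CC(Br)CC=O | intermediate
3 | 2-(2-bromopropyl)-1,3-dioxane (racemic) | CC(Br)CC1OCCCO1 | intermediate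
4 | diethyl oxalate | CCOC(=O)C(=O)OCC | starting material
5 | [1-(1,3-dioxan-2-yl)propan-2-yl]magnesium bromide | CC([Mg]Br)CC1OCCCO1 | intermediate
6 | ethyl 4-(1,3-dioxan-2-yl)-3-methyl-2-oxobutanoate (racemic) | CCOC(=O)C(=O)C(C)CC1OCCCO1 | intermediate
7 | 3-methyl-2,5-dioxopentanoic acid (racemic) | CC(CC=O)C(=O)C(=O)O | intermediate
8 | 4-methyl-2-oxo-2H-pyran-3-yl acetate | CC(=O)OC1=C(C)C=COC1=O | intermediate
9 | 3-hydroxy-4-methyl-2H-pyran-2-one | CC1=C(O)C(=O)OC=C1 | intermediate
10 | methacrolein | CC(=C)C=O | starting material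
11 | (1S,4R,8S)-4-hydroxy-5,8-dimethyl-3-oxo-2-oxabicyclo[2.2.2]oct-5-ene-8-carbaldehyde | O=C1O[C@H]2C[C@](C)(C=O)[C@]1(O)C(C)=C2 | intermediate
12 | (E)-tosylhydrazone of 11, (1S,4R,8R) | O=C1O[C@H]2C[C@](C)(/C=N/NS(=O)(=O)c3ccc(C)cc3)[C@]1(O)C(C)=C2 | intermediate
13 | N'-{[(1S,4R,8R)-4-hydroxy-5,8-dimethyl-3-oxo-2-oxabicyclo[2.2.2]oct-5-en-8-yl]methyl}-4-methylbenzenesulfonohydrazide | O=C1O[C@H]2C[C@](C)(CNNS(=O)(=O)c3ccc(C)cc3)[C@]1(O)C(C)=C2 | intermediate
14 | (1S,4S)-4-hydroxy-5,8,8-trimethyl-2-oxabicyclo[2.2.2]oct-5-en-3-one | O=C1O[C@H]2CC(C)(C)[C@]1(O)C(C)=C2 | intermediate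
15 | (1S,4S)-5,8,8-trimethyl-2-oxabicyclo[2.2.2]oct-5-ene-3,4-diol (C3 epimers) | OC1O[C@H]2CC(C)(C)[C@]1(O)C(C)=C2 | intermediate
16 | ethyl (2E)-4-(diethoxyphosphoryl)-3-methylbut-2-enoate (the commercial E/Z mixture serves) | CCOC(=O)/C=C(\C)CP(=O)(OCC)OCC | starting material
17 | lithium salt of 16 | CCOC(=O)/C=C(\C)[CH-]P(=O)(OCC)OCC.[Li+] | intermediate
18 | (1S,4S)-1,4-dihydroxy-2,6,6-trimethylcyclohex-2-ene-1-carbaldehyde | O=C[C@]1(O)C(C)(C)C[C@H](O)C=C1C | intermediate
19 | ethyl (2E,4E)-5-[(1S,4S)-1,4-dihydroxy-2,6,6-trimethylcyclohex-2-en-1-yl]-3-methylpenta-2,4-dienoate | CCOC(=O)/C=C(C)/C=C/[C@]1(O)C(C)(C)C[C@H](O)C=C1C | intermediate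
20 | 4-O-TBS ether of 19 | CCOC(=O)/C=C(C)/C=C/[C@]1(O)C(C)(C)C[C@H](O[Si](C)(C)C(C)(C)C)C=C1C | intermediate
21 | (3S,4R,5R,6S)-4,5-epoxide of 20 (carotenoid numbering; epoxide cis to O6) | CCOC(=O)/C=C(C)/C=C/[C@]1(O)C(C)(C)C[C@H](O[Si](C)(C)C(C)(C)C)[C@H]2O[C@@]12C | intermediate
22 | (2E,4E)-5-[(1S,2R,4S)-4-(TBS-oxy)-1,2-dihydroxy-2,6,6-trimethylcyclohexyl]-3-methylpenta-2,4-dien-1-ol | OC/C=C(C)/C=C/[C@]1(O)C(C)(C)C[C@H](O[Si](C)(C)C(C)(C)C)C[C@@]1(C)O | intermediate
23 | allylic chloride from 22 | ClC/C=C(C)/C=C/[C@]1(O)C(C)(C)C[C@H](O[Si](C)(C)C(C)(C)C)C[C@@]1(C)O | intermediate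
24 | ring A C15 tributylphosphonium chloride | CCCC[P+](CCCC)(CCCC)C/C=C(C)/C=C/[C@]1(O)C(C)(C)C[C@H](O[Si](C)(C)C(C)(C)C)C[C@@]1(C)O.[Cl-] | intermediate
25 | (4R,6R)-4-hydroxy-2,2,6-trimethylcyclohexan-1-one | O=C1C(C)(C)C[C@H](O)C[C@H]1C | starting material
26 | (4R,6R)-4-(TBS-oxy)-2,2,6-trimethylcyclohexan-1-one | O=C1C(C)(C)C[C@H](O[Si](C)(C)C(C)(C)C)C[C@H]1C | intermediate
27 | lithium enolate of 26 | CC1=C(O[Li])C(C)(C)C[C@H](O[Si](C)(C)C(C)(C)C)C1 | intermediate
28 | (4R)-4-(TBS-oxy)-2,6,6-trimethylcyclohex-1-en-1-yl trifluoromethanesulfonate | CC1=C(OS(=O)(=O)C(F)(F)F)C(C)(C)C[C@H](O[Si](C)(C)C(C)(C)C)C1 | intermediate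
29 | (E)-3-methylpent-2-en-4-yn-1-ol | C#C/C(C)=C/CO | starting material
30 | (2E)-5-[(4R)-4-(TBS-oxy)-2,6,6-trimethylcyclohex-1-en-1-yl]-3-methylpent-2-en-4-yn-1-ol | CC1=C(C#C/C(C)=C/CO)C(C)(C)C[C@H](O[Si](C)(C)C(C)(C)C)C1 | intermediate
31 | allylic chloride from 30 | CC1=C(C#C/C(C)=C/CCl)C(C)(C)C[C@H](O[Si](C)(C)C(C)(C)C)C1 | intermediate
32 | ring B C15 tributylphosphonium chloride | CC1=C(C#C/C(C)=C/C[P+](CCCC)(CCCC)CCCC)C(C)(C)C[C@H](O[Si](C)(C)C(C)(C)C)C1.[Cl-] | intermediate
33 | (2E,4E,6E)-2,7-dimethylocta-2,4,6-trienedial | O=C/C(C)=C/C=C/C=C(C)/C=O | starting material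
34 | ylide from 32 | CC1=C(C#C/C(C)=C/[CH-][P+](CCCC)(CCCC)CCCC)C(C)(C)C[C@H](O[Si](C)(C)C(C)(C)C)C1 | intermediate
35 | (3R)-3-(TBS-oxy)-7,8-didehydro-12'-apo-beta-caroten-12'-al | CC1=C(C#C/C(C)=C/C=C/C(C)=C/C=C/C=C(C)/C=O)C(C)(C)C[C@H](O[Si](C)(C)C(C)(C)C)C1 | intermediate
36 | ylide from 24 | CCCC[P+](CCCC)(CCCC)[CH-]/C=C(C)/C=C/[C@]1(O)C(C)(C)C[C@H](O[Si](C)(C)C(C)(C)C)C[C@@]1(C)O | intermediate
37 | 3,3'-bis-TBS ether of 38 | CC1=C(C#C/C(C)=C/C=C/C(C)=C/C=C/C=C(C)/C=C/C=C(C)/C=C/[C@]2(O)C(C)(C)C[C@H](O[Si](C)(C)C(C)(C)C)C[C@@]2(C)O)C(C)(C)C[C@H](O[Si](C)(C)C(C)(C)C)C1 | intermediate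
38 | (3S,5R,6S,3'R)-7',8'-didehydro-5,6-dihydro-beta,beta-carotene-3,5,6,3'-tetrol | CC1=C(C#C/C(C)=C/C=C/C(C)=C/C=C/C=C(C)/C=C/C=C(C)/C=C/[C@]2(O)C(C)(C)C[C@H](O)C[C@@]2(C)O)C(C)(C)C[C@H](O)C1 | target

**Totals**
Total step count: 20.
Longest linear sequence: 15 steps (steps 1 to 13, then 19 and 20).

**Steps most likely to fail**

Step 5. After the first carbon–carbon bond has formed, proton loss at C3 may re-aromatise the pyrone faster than the crowded C1–C6 closure. The two faces of the pyrone may also be told apart poorly. The fallback uses known reactions only and takes ring A from the chiral pool. It sets out from 26 and comes back at 22.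
- Ketone 26 is converted with Me3SiOTf and Et3N into the trimethylsilyl enol ether F1.
- Rubottom oxidation (m-CPBA, NaHCO3, then dilute acid) on the face away from the silyloxy group gives the alpha-hydroxy ketone F2.
- The dilithio derivative of 29 adds axially to the carbonyl group, away from the axial C5 oxygen and the axial C1 methyl, to give the enyne triol F3.
- LiAlH4 in THF reduces the propargylic triple bond to the E alkene, which is 22.

Step 3. The 1,4-dicarbonyl unit may close to a furan, or five-membered ring tautomers may be trapped as acetates, in place of six-membered enol lactonisation. The fallback masks the ketone until the ring exists. It sets out from 1 and comes back at 9.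
- Base-catalysed conjugate addition of ethyl 1,3-dithiane-2-carboxylate to 1 gives the dithiane aldehyde ester F4.
- Saponification (LiOH) and closure with Ac2O and NaOAc give the spiro dithiane enol lactone F5, in which no furan can form.
- Alkylative hydrolysis of the dithiane (MeI, CaCO3, aqueous MeCN) frees the 3-oxo group, which tautomerises to 9.

Step 9. The bicyclic lactol may be reluctant to open, and attack on the neopentyl-type aldehyde may be slow. The alpha-hydroxy aldehyde may undergo alpha-ketol rearrangement under base, or the free O3 alkoxide may add back to the dienoate. The fallback olefinates a free, O3-protected aldehyde. It sets out from 14 and comes back at 20.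
- Lactone 14 is opened with MeNH(OMe)·HCl and i-PrMgCl to the Weinreb amide F6.
- Silylation with TBSCl and imidazole gives the O3-silylated amide F7.
- i-Bu2AlH at −78 °C gives the silyloxy hydroxy aldehyde F8.
- The phosphonate anion 17 then converts F8 directly into 20.

**Further compounds**
F1 | step 5 | tert-butyl(dimethyl){[(1R)-3,5,5-trimethyl-4-(trimethylsilyloxy)cyclohex-3-en-1-yl]oxy}silane | CC1=C(O[Si](C)(C)C)C(C)(C)C[C@H](O[Si](C)(C)C(C)(C)C)C1
F2 | step 5 | (2R,4S)-4-{[tert-butyl(dimethyl)silyl]oxy}-2-hydroxy-2,6,6-trimethylcyclohexan-1-one | O=C1C(C)(C)C[C@H](O[Si](C)(C)C(C)(C)C)C[C@@]1(C)O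
F3 | step 5 | (2E)-5-[(1R,2R,4S)-4-{[tert-butyl(dimethyl)silyl]oxy}-1,2-dihydroxy-2,6,6-trimethylcyclohexyl]-3-methylpent-2-en-4-yn-1-ol | OC/C=C(C)/C#C[C@]1(O)C(C)(C)C[C@H](O[Si](C)(C)C(C)(C)C)C[C@@]1(C)O
F4 | step 3 | ethyl 2-(4-oxobutan-2-yl)-1,3-dithiane-2-carboxylate (racemic) | CCOC(=O)C1(C(C)CC=O)SCCCS1
F5 | step 3 | 11-methyl-8-oxa-1,5-dithiaspiro[5.5]undec-9-en-7-one (racemic) | CC1C=COC(=O)C12SCCCS2
F6 | step 9 | (1S,4S)-1,4-dihydroxy-N-methoxy-N,2,6,6-tetramethylcyclohex-2-ene-1-carboxamide | CON(C)C(=O)[C@]1(O)C(C)(C)C[C@H](O)C=C1C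
F7 | step 9 | (1S,4S)-4-{[tert-butyl(dimethyl)silyl]oxy}-1-hydroxy-N-methoxy-N,2,6,6-tetramethylcyclohex-2-ene-1-carboxamide | CON(C)C(=O)[C@]1(O)C(C)(C)C[C@H](O[Si](C)(C)C(C)(C)C)C=C1C
F8 | step 9 | (1S,4S)-4-{[tert-butyl(dimethyl)silyl]oxy}-1-hydroxy-2,6,6-trimethylcyclohex-2-ene-1-carbaldehyde | O=C[C@]1(O)C(C)(C)C[C@H](O[Si](C)(C)C(C)(C)C)C=C1C
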